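**Strategy**

The cyclopenta[c]pyridine core is cut back to a cis-fused dichlorocyclobutanone. In the target, methyl-bearing C7 lies between oxygenated C6 and ring-fusion carbon C7a of the five-membered ring (C4a–C5–C6–C7–C7a), which is where a diazoalkane carbon enters a fused cyclobutanone. One operation, diazoethane insertion into C6–C7a, forms C6–C7 and C7–C7a, enlarges the four-membered ring to the cyclopentanone and brings in the C7 methyl. Its substrate is the enantiopure dichloroketene adduct of an N-carbomethoxy-5-methyl-1,2-dihydropyridine, which keeps the C3=C4 enecarbamate for later hydrogenation. The core alcohol is then joined by Mitsunobu inversion to a geraniol-derived diacid half-ester.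

Key step: step 4

**Remarks and assumptions**

- Core atoms are numbered as in cyclopenta[c]pyridine (C1, N2, C3, C4, C4a, C5, C6, C7, C7a), also for the bicyclic precursors.
- The substrate of the key step carries the ketone at C8, next to the bridgehead that bears the CH2N group, and the CCl2 group at C7 (7,7-dichloro-8-oxo). Only this regiochemistry maps onto C6 and C5 of the target.
- Read literally, the target SMILES places the tertiary and the secondary hydroxyl of the cyclohexane unit on opposite faces, with the hydroxyethyl arm cis to the secondary OH. "trans" in the names below means this, and the route builds exactly this isomer.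
- Small-hydride reduction of the C6 ketone is expected to give the C6 epimer of the alcohol needed, so the core is attached with inversion.

**Route**

Step 1
Reactants: 1 3-methylpyridine
Product: 3 methyl 5-methylpyridine-1(2H)-carboxylate, via acylpyridinium chloride 2 (not isolated)
Conditions: ClCO2Me, NaBH4, MeOH, −78 °C
Reagents that add atoms: methyl chloroformate COC(=O)Cl
Why: Fowler reduction: the pyridine is acylated in the flask and borohydride adds to an α-carbon of acylpyridinium ion 2, preferentially at C6, the α-position remote from the methyl group, to give 1,2-dihydropyridine 3; the 3-methyl isomer from attack at C2 is expected as a by-product and is removed as its cycloadduct after step 2.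

Step 2
Reactants: 3 methyl 5-methylpyridine-1(2H)-carboxylate; 4 trichloroacetyl chloride
Product: 6 rac-methyl (1R*,6S*)-7,7-dichloro-5-methyl-8-oxo-3-azabicyclo[4.2.0]oct-4-ene-3-carboxylate, via dichloroketene 5 (not isolated)
Conditions: Zn–Cu couple, Et2O–DME, ultrasound, 15–20 °C
Reagents that add atoms: none
Why: Thermal ketene–alkene [2+2] cycloaddition: dichloroketene, made by zinc dechlorination of 4, adds suprafacially across the cis C3=C4 bond (dihydropyridine numbering) so that the ring fusion is cis, and its carbonyl carbon bonds to the diene terminus C3 because the charge that builds up at C4 is allylic and nitrogen-stabilised, which places C=O next to the CH2N-bearing bridgehead and CCl2 next to the alkene-bearing one, while the methyl-substituted enecarbamate bond C5=C6 is the more hindered site.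

Step 3
Reactants: 6 rac-methyl (1R*,6S*)-7,7-dichloro-5-methyl-8-oxo-3-azabicyclo[4.2.0]oct-4-ene-3-carboxylate
Product: 7 methyl (1R,6S)-7,7-dichloro-5-methyl-8-oxo-3-azabicyclo[4.2.0]oct-4-ene-3-carboxylate
Conditions: ketoreductase (from a screening panel), NADP+ (cat.), i-PrOH, phosphate buffer pH 7–MTBE, 25 °C, stopped near half conversion
Reagents that add atoms: none
Why: Enzymatic kinetic resolution by enantioselective carbonyl reduction: a ketoreductase picked from a screening panel should reduce the (1S,6R)-ketone to its cyclobutanol and leave the (1R,6S)-ketone, which is separated by chromatography, a mode of resolution documented for bicyclic α,α-dichlorocyclobutanones with microbial reductases.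

Step 4
Reactants: 7 methyl (1R,6S)-7,7-dichloro-5-methyl-8-oxo-3-azabicyclo[4.2.0]oct-4-ene-3-carboxylate; 8 N-ethyl-N-nitrosourea
Product: 11 methyl (4aS,7R,7aR)-5,5-dichloro-4,7-dimethyl-6-oxo-1,4a,5,6,7,7a-hexahydro-2H-cyclopenta[c]pyridine-2-carboxylate, via diazoethane 9 (not isolated), via diazonium betaine 10 (not isolated)
Conditions: 8, aq. KOH, Et2O, 0 °C (ethereal diazoethane, dried over KOH); added to 7 in Et2O–MeOH, −78 → 0 °C; AcOH quench; then silica gel, CH2Cl2, rt
Reagents that add atoms: none
Why: Diazoethane adds through its carbon to the strained, chlorine-activated C6 carbonyl to give diazonium betaine 10, which loses N2 while C7a shifts from C6 to the new carbon, so that C6–C7 and C7–C7a are formed in one event. The closest known reaction type is the diazoalkane homologation (Büchner–Curtius–Schlotterbeck type) of α,α-dichlorocyclobutanones made from dichloroketene, which is established chemistry. The five-membered ring C4a–C5–C6–C7–C7a arises by one-carbon enlargement of the four-membered ring through this 1,2-shift, not by a cyclisation, and release of cyclobutanone strain drives it. The selectivity needed is migration of C7a instead of C5, and the two chlorines secure it by making C5 electron-poor and slow to migrate; they also retard a second insertion into the less strained product. C7a migrates with retention, so the cis ring fusion at C4a and C7a set in step 2 is carried over. C7 is formed as a mixture of epimers but lies α to the ketone, and equilibration (silica gel here, completed in step 5) should favour the methyl group on the convex face, trans to C1, as in the target; the electron-rich enecarbamate is inert to the nucleophilic diazoalkane.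

Step 5
Reactants: 11 methyl (4aS,7R,7aR)-5,5-dichloro-4,7-dimethyl-6-oxo-1,4a,5,6,7,7a-hexahydro-2H-cyclopenta[c]pyridine-2-carboxylate
Product: 12 methyl (4aS,7R,7aS)-4,7-dimethyl-6-oxo-1,4a,5,6,7,7a-hexahydro-2H-cyclopenta[c]pyridine-2-carboxylate
Conditions: Zn–Cu couple, NH4Cl, MeOH, rt; crude then K2CO3 (cat.), MeOH, rt
Reagents that add atoms: none
Why: Reductive dehalogenation of an α,α-dichloroketone by zinc (two electron-transfer/protonation events through zinc enolates) removes both chlorines at C5 without touching carbamate or alkene, and the mild basic finish completes the equilibration of C7 to the convex-face methyl epimer, C4a and C7a not being enolisable.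

Step 6
Reactants: 12 methyl (4aS,7R,7aS)-4,7-dimethyl-6-oxo-1,4a,5,6,7,7a-hexahydro-2H-cyclopenta[c]pyridine-2-carboxylate
Product: 13 methyl (4S,4aR,7R,7aS)-4,7-dimethyl-6-oxooctahydro-2H-cyclopenta[c]pyridine-2-carboxylate
Conditions: H2 (3 atm), 10% Pd/C, EtOAc, rt
Reagents that add atoms: none
Why: Heterogeneous catalytic hydrogenation of the trisubstituted enecarbamate: hydrogen should be delivered to the convex face of the cis-fused bicycle, the face of H-4a and H-7a, because the C4a–C5 bond stands pseudo-axial on the other face to avoid allylic strain with the C4 methyl, which sets C4 as S with H-4 cis to H-4a.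

Step 7
Reactants: 13 methyl (4S,4aR,7R,7aS)-4,7-dimethyl-6-oxooctahydro-2H-cyclopenta[c]pyridine-2-carboxylate
Product: 14 (4S,4aR,6R,7R,7aS)-2,4,7-trimethyloctahydro-1H-cyclopenta[c]pyridin-6-ol
Conditions: LiAlH4 (excess), THF, −78 °C → reflux; Fieser work-up
Reagents that add atoms: none
Why: Hydride reduction with LiAlH4: at low temperature the small hydride should attack the C6 ketone from the convex face, cis to the C7 methyl as small hydrides do with 2-methylcyclopentanones, to give the 6R alcohol with OH trans to that methyl, and on heating the methyl carbamate is reduced to the N-methyl amine.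

Step 8
Reactants: 15 tyrosol
Product: 16 4-hydroxy-4-(2-hydroxyethyl)cyclohexa-2,5-dien-1-one
Conditions: PhI(OAc)2, MeCN–H2O, 0 °C
Reagents that add atoms: water O
Why: Oxidative dearomatisation of a para-alkylphenol with an iodine(III) reagent: the oxidised phenol is captured by water at the para carbon to give the para-quinol, and no stereocentre is formed.

Step 9
Reactants: 16 4-hydroxy-4-(2-hydroxyethyl)cyclohexa-2,5-dien-1-one
Product: 17 4-hydroxy-4-(2-hydroxyethyl)cyclohexan-1-one
Conditions: H2 (1 atm), 5% Rh/Al2O3, EtOAc, rt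
Reagents that add atoms: none
Why: Catalytic hydrogenation of the two enone C=C bonds under neutral conditions, where rhodium on alumina limits hydrogenolysis or re-aromatisation at the tertiary carbinol and the absence of acid or base avoids oxa-Michael closure of the side-chain hydroxyl.

Step 10
Reactants: 17 4-hydroxy-4-(2-hydroxyethyl)cyclohexan-1-one
Product: 18 trans-1-(2-hydroxyethyl)cyclohexane-1,4-diol
Conditions: LiBH(s-Bu)3 (excess), THF, −78 °C; then NaOH, H2O2, 0 °C
Reagents that add atoms: none
Why: Diastereoselective ketone reduction with a bulky trialkylborohydride: in the favoured chair the hydroxyethyl arm is equatorial and the tertiary OH axial, and the reagent attacks along the equatorial direction to give the axial secondary alcohol, so the two hydroxyls end up trans; the minor cis isomer is removed by crystallisation.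

Step 11
Reactants: 19 geranyl acetate
Product: 21 (2E,6E)-3,7-dimethyl-8-oxoocta-2,6-dien-1-yl acetate, via 8-hydroxygeranyl acetate 20 (not isolated)
Conditions: SeO2 (cat.), t-BuOOH, salicylic acid (cat.), CH2Cl2, rt; crude then MnO2, CH2Cl2, rt
Reagents that add atoms: selenium dioxide O=[Se]=O; tert-butyl hydroperoxide CC(C)(C)OO
Why: Selenium dioxide allylic oxidation (ene reaction then [2,3]-sigmatropic shift) attacks the E-methyl group of the terminal trisubstituted alkene, and MnO2 then carries the allylic alcohol on so that alcohol and aldehyde converge on 21 with the 6E geometry retained.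

Step 12
Reactants: 21 (2E,6E)-3,7-dimethyl-8-oxoocta-2,6-dien-1-yl acetate
Product: 22 (2E,6E)-8-acetoxy-2,6-dimethylocta-2,6-dienoic acid
Conditions: NaClO2, NaH2PO4, 2-methyl-2-butene, t-BuOH–H2O, rt
Reagents that add atoms: sodium chlorite [Na+].[O-]Cl=O
Why: Pinnick oxidation converts the enal into the acid without isomerising either alkene, with 2-methyl-2-butene trapping the hypochlorite formed.

Step 13
Reactants: 22 (2E,6E)-8-acetoxy-2,6-dimethylocta-2,6-dienoic acid; 18 trans-1-(2-hydroxyethyl)cyclohexane-1,4-diol
Product: 23 2-(trans-1,4-dihydroxycyclohexyl)ethyl (2E,6E)-8-acetoxy-2,6-dimethylocta-2,6-dienoate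
Conditions: EDC·HCl, DMAP (cat.), CH2Cl2–DMF, 0 °C → rt
Reagents that add atoms: none
Why: Steglich esterification: the unhindered primary hydroxyl of 18 is acylated much faster than the axial secondary and the tertiary hydroxyl.

Step 14
Reactants: 23 2-(trans-1,4-dihydroxycyclohexyl)ethyl (2E,6E)-8-acetoxy-2,6-dimethylocta-2,6-dienoate
Product: 24 2-[trans-4-(tert-butyldimethylsilyloxy)-1-hydroxycyclohexyl]ethyl (2E,6E)-8-acetoxy-2,6-dimethylocta-2,6-dienoate
Conditions: TBSCl, imidazole, DMF, rt → 40 °C
Reagents that add atoms: tert-butyldimethylsilyl chloride CC(C)(C)[Si](C)(C)Cl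
Why: Silyl ether formation with a silyl chloride and imidazole protects the secondary hydroxyl, which would otherwise compete as an alcohol partner in step 17, while the tertiary hydroxyl does not react under these conditions.

Step 15
Reactants: 24 2-[trans-4-(tert-butyldimethylsilyloxy)-1-hydroxycyclohexyl]ethyl (2E,6E)-8-acetoxy-2,6-dimethylocta-2,6-dienoate
Product: 25 2-[trans-4-(tert-butyldimethylsilyloxy)-1-hydroxycyclohexyl]ethyl (2E,6E)-8-hydroxy-2,6-dimethylocta-2,6-dienoate
Conditions: K2CO3 (cat.), MeOH, 0 °C
Reagents that add atoms: none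
Why: Base-catalysed transesterification (methanolysis) removes the unhindered primary acetate far faster than it attacks the α-branched conjugated ester, and the silyl ether is stable.

Step 16
Reactants: 25 2-[trans-4-(tert-butyldimethylsilyloxy)-1-hydroxycyclohexyl]ethyl (2E,6E)-8-hydroxy-2,6-dimethylocta-2,6-dienoate
Product: 27 (2E,6E)-8-{2-[trans-4-(tert-butyldimethylsilyloxy)-1-hydroxycyclohexyl]ethoxy}-3,7-dimethyl-8-oxoocta-2,6-dienoic acid, via enal 26 (not isolated)
Conditions: MnO2, CH2Cl2, rt; filtered; then NaClO2, NaH2PO4, 2-methyl-2-butene, t-BuOH–H2O, 0 °C → rt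
Reagents that add atoms: sodium chlorite [Na+].[O-]Cl=O
Why: Allylic alcohol oxidation with MnO2 followed by Pinnick oxidation of the crude enal gives the 3-methyl-2-enoic acid with the 2E geometry kept, and neither reagent affects the tertiary alcohol, the silyl ether or the ester.

Step 17
Reactants: 27 (2E,6E)-8-{2-[trans-4-(tert-butyldimethylsilyloxy)-1-hydroxycyclohexyl]ethoxy}-3,7-dimethyl-8-oxoocta-2,6-dienoic acid; 14 (4S,4aR,6R,7R,7aS)-2,4,7-trimethyloctahydro-1H-cyclopenta[c]pyridin-6-ol
Product: 28 1-{2-[trans-4-(tert-butyldimethylsilyloxy)-1-hydroxycyclohexyl]ethyl} 8-[(4S,4aR,6S,7R,7aS)-2,4,7-trimethyloctahydro-1H-cyclopenta[c]pyridin-6-yl] (2E,6E)-2,6-dimethylocta-2,6-dienedioate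
Conditions: PPh3, DIAD, THF, 0 °C → rt
Reagents that add atoms: none
Why: Mitsunobu esterification: the alkoxyphosphonium ion of the C6 alcohol is displaced by the carboxylate in an SN2 reaction with inversion, turning 6R into the 6S ester with oxygen cis to the C7 methyl as the target requires, while the tertiary alcohol of 27 is inert and the tertiary amine is tolerated.

Step 18
Reactants: 28 1-{2-[trans-4-(tert-butyldimethylsilyloxy)-1-hydroxycyclohexyl]ethyl} 8-[(4S,4aR,6S,7R,7aS)-2,4,7-trimethyloctahydro-1H-cyclopenta[c]pyridin-6-yl] (2E,6E)-2,6-dimethylocta-2,6-dienedioate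
Product: 29 1-[2-(trans-1,4-dihydroxycyclohexyl)ethyl] 8-[(4S,4aR,6S,7R,7aS)-2,4,7-trimethyloctahydro-1H-cyclopenta[c]pyridin-6-yl] (2E,6E)-2,6-dimethylocta-2,6-dienedioate (CNP0298382.1)
Conditions: HF·pyridine, pyridine, THF, 0 °C → rt; NaHCO3 work-up
Reagents that add atoms: none
Why: Fluoride-mediated silyl ether cleavage under buffered, non-basic conditions leaves both enoate esters, the tertiary alcohol and the amine untouched and releases the target.

**Compound list**

1 | 3-methylpyridine | Cc1cccnc1 | starting material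
2 | 1-(methoxycarbonyl)-3-methylpyridin-1-ium chloride | COC(=O)[n+]1cccc(C)c1.[Cl-] | intermediate
3 | methyl 5-methylpyridine-1(2H)-carboxylate | COC(=O)N1CC=CC(C)=C1 | intermediate
4 | trichloroacetyl chloride | ClC(Cl)(Cl)C(Cl)=O | starting material
5 | dichloroketene | ClC(Cl)=C=O | intermediate
6 | rac-methyl (1R*,6S*)-7,7-dichloro-5-methyl-8-oxo-3-azabicyclo[4.2.0]oct-4-ene-3-carboxylate (cis-fused racemate; one enantiomer drawn) | O=C1C(Cl)(Cl)[C@H]2[C@@H]1CN(C(=O)OC)C=C2C | intermediate
7 | methyl (1R,6S)-7,7-dichloro-5-methyl-8-oxo-3-azabicyclo[4.2.0]oct-4-ene-3-carboxylate | O=C1C(Cl)(Cl)[C@H]2[C@@H]1CN(C(=O)OC)C=C2C | intermediate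
8 | N-ethyl-N-nitrosourea | CCN(N=O)C(N)=O | starting material
9 | diazoethane | CC=[N+]=[N-] | intermediate
10 | methyl (1R,6S)-7,7-dichloro-8-(1-diazonioethyl)-5-methyl-8-oxido-3-azabicyclo[4.2.0]oct-4-ene-3-carboxylate (diazonium betaine) | CC([N+]#N)C1([O-])C(Cl)(Cl)[C@H]2[C@@H]1CN(C(=O)OC)C=C2C | intermediate
11 | methyl (4aS,7R,7aR)-5,5-dichloro-4,7-dimethyl-6-oxo-1,4a,5,6,7,7a-hexahydro-2H-cyclopenta[c]pyridine-2-carboxylate | O=C1C(Cl)(Cl)[C@H]2[C@H](CN(C(=O)OC)C=C2C)[C@H]1C | intermediate
12 | methyl (4aS,7R,7aS)-4,7-dimethyl-6-oxo-1,4a,5,6,7,7a-hexahydro-2H-cyclopenta[c]pyridine-2-carboxylate | O=C1C[C@H]2[C@H](CN(C(=O)OC)C=C2C)[C@H]1C | intermediate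
13 | methyl (4S,4aR,7R,7aS)-4,7-dimethyl-6-oxooctahydro-2H-cyclopenta[c]pyridine-2-carboxylate | O=C1C[C@H]2[C@H](CN(C(=O)OC)C[C@H]2C)[C@H]1C | intermediate
14 | (4S,4aR,6R,7R,7aS)-2,4,7-trimethyloctahydro-1H-cyclopenta[c]pyridin-6-ol | O[C@@H]1C[C@H]2[C@H](CN(C)C[C@H]2C)[C@H]1C | intermediate
15 | tyrosol | OCCc1ccc(O)cc1 | starting material
16 | 4-hydroxy-4-(2-hydroxyethyl)cyclohexa-2,5-dien-1-one | O=C1C=CC(O)(CCO)C=C1 | intermediate
17 | 4-hydroxy-4-(2-hydroxyethyl)cyclohexan-1-one | O=C1CCC(O)(CCO)CC1 | intermediate
18 | trans-1-(2-hydroxyethyl)cyclohexane-1,4-diol | OCC[C@]1(O)CC[C@H](O)CC1 | intermediate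
19 | geranyl acetate | CC(C)=CCC/C(C)=C/COC(C)=O | starting material
20 | (2E,6E)-8-hydroxy-3,7-dimethylocta-2,6-dien-1-yl acetate | OC/C(C)=C/CC/C(C)=C/COC(C)=O | intermediate
21 | (2E,6E)-3,7-dimethyl-8-oxoocta-2,6-dien-1-yl acetate | O=C/C(C)=C/CC/C(C)=C/COC(C)=O | intermediate
22 | (2E,6E)-8-acetoxy-2,6-dimethylocta-2,6-dienoic acid | OC(=O)/C(C)=C/CC/C(C)=C/COC(C)=O | intermediate
23 | 2-(trans-1,4-dihydroxycyclohexyl)ethyl (2E,6E)-8-acetoxy-2,6-dimethylocta-2,6-dienoate | C/C(=C\COC(C)=O)CC/C=C(\C)C(=O)OCC[C@]1(O)CC[C@H](O)CC1 | intermediate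
24 | 2-[trans-4-(tert-butyldimethylsilyloxy)-1-hydroxycyclohexyl]ethyl (2E,6E)-8-acetoxy-2,6-dimethylocta-2,6-dienoate | C/C(=C\COC(C)=O)CC/C=C(\C)C(=O)OCC[C@]1(O)CC[C@H](O[Si](C)(C)C(C)(C)C)CC1 | intermediate
25 | 2-[trans-4-(tert-butyldimethylsilyloxy)-1-hydroxycyclohexyl]ethyl (2E,6E)-8-hydroxy-2,6-dimethylocta-2,6-dienoate | C/C(=C\CO)CC/C=C(\C)C(=O)OCC[C@]1(O)CC[C@H](O[Si](C)(C)C(C)(C)C)CC1 | intermediate
26 | 2-[trans-4-(tert-butyldimethylsilyloxy)-1-hydroxycyclohexyl]ethyl (2E,6E)-2,6-dimethyl-8-oxoocta-2,6-dienoate | C/C(=C\C=O)CC/C=C(\C)C(=O)OCC[C@]1(O)CC[C@H](O[Si](C)(C)C(C)(C)C)CC1 | intermediate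
27 | (2E,6E)-8-{2-[trans-4-(tert-butyldimethylsilyloxy)-1-hydroxycyclohexyl]ethoxy}-3,7-dimethyl-8-oxoocta-2,6-dienoic acid | C/C(=C\C(=O)O)CC/C=C(\C)C(=O)OCC[C@]1(O)CC[C@H](O[Si](C)(C)C(C)(C)C)CC1 | intermediate
28 | 1-{2-[trans-4-(tert-butyldimethylsilyloxy)-1-hydroxycyclohexyl]ethyl} 8-[(4S,4aR,6S,7R,7aS)-2,4,7-trimethyloctahydro-1H-cyclopenta[c]pyridin-6-yl] (2E,6E)-2,6-dimethylocta-2,6-dienedioate | C/C(=C\C(=O)O[C@H]1C[C@H]2[C@H](CN(C)C[C@H]2C)[C@H]1C)CC/C=C(\C)C(=O)OCC[C@]1(O)CC[C@H](O[Si](C)(C)C(C)(C)C)CC1 | intermediate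
29 | 1-[2-(trans-1,4-dihydroxycyclohexyl)ethyl] 8-[(4S,4aR,6S,7R,7aS)-2,4,7-trimethyloctahydro-1H-cyclopenta[c]pyridin-6-yl] (2E,6E)-2,6-dimethylocta-2,6-dienedioate (CNP0298382.1) | C/C(=C\C(=O)O[C@H]1C[C@H]2[C@H](CN(C)C[C@H]2C)[C@H]1C)CC/C=C(\C)C(=O)OCC[C@]1(O)CC[C@H](O)CC1 | target

**Step count**

Total: 18 steps. Longest linear sequence: 9 steps (steps 1–7, 17, 18; the tyrosol branch, steps 8–10 and 13–18, is equally long).

**Steps most likely to fail**

1. Step 4 (ring expansion). The 1,2-shift may lose regiocontrol, a second diazoethane may insert into the product ketone, epoxide may form by O-closure of the betaine, or the unstable diazoalkane may decompose before it reacts. The fallback sets out from 7 and returns at 11. Compound 7 is homologated with diazomethane (Et2O–MeOH, 0 °C), the most widely used reagent for this ring expansion, to methyl (4aS,7aR)-5,5-dichloro-4-methyl-6-oxo-1,4a,5,6,7,7a-hexahydro-2H-cyclopenta[c]pyridine-2-carboxylate F1, in which C7 is the only enolisable position. Its lithium enolate (LiHMDS, THF, −78 °C, kept cold to avoid Favorskii-type contraction) is methylated with MeI on the convex face, which gives 11 with the C7 methyl introduced by a separate alkylation.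

2. Step 3 (resolution). The reductase may discriminate the enantiomers poorly, or the electrophilic dichloroketone may hydrate and cleave in the aqueous buffer during the slow enzymatic reaction. The fallback sets out from 6 and returns at 7. Racemic 6 is reduced with NaBH4 (MeOH, −40 °C, hydride from the convex face) to the racemic endo-cyclobutanol, rac-methyl (1R*,6S*,8S*)-7,7-dichloro-8-hydroxy-5-methyl-3-azabicyclo[4.2.0]oct-4-ene-3-carboxylate F2. It is resolved in organic solvent by lipase-catalysed acyl transfer (Burkholderia cepacia lipase, vinyl acetate, MTBE), with a lipase chosen so that the unwanted enantiomer is converted into methyl (1S,6R,8R)-8-acetoxy-7,7-dichloro-5-methyl-3-azabicyclo[4.2.0]oct-4-ene-3-carboxylate F3 and methyl (1R,6S,8S)-7,7-dichloro-8-hydroxy-5-methyl-3-azabicyclo[4.2.0]oct-4-ene-3-carboxylate F4 is left. Dess–Martin oxidation of F4 gives enantiopure 7.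

3. Step 17 (fragment union with inversion). Displacement must occur next to the cis C7 methyl, so the activated alcohol may eliminate to the cyclopentene, or acyl transfer may occur without inversion; the modest acidity of the enoic acid slows the productive pathway. The fallback sets out from 14 and returns at 28, separating inversion from coupling. Mitsunobu reaction of 14 with 4-nitrobenzoic acid (PPh3, DIAD, THF), the standard more acidic partner for hindered alcohols, gives (4S,4aR,6S,7R,7aS)-2,4,7-trimethyloctahydro-1H-cyclopenta[c]pyridin-6-yl 4-nitrobenzoate F5. Methanolysis (K2CO3, MeOH) gives (4S,4aR,6S,7R,7aS)-2,4,7-trimethyloctahydro-1H-cyclopenta[c]pyridin-6-ol F6, whose convex-face hydroxyl is acylated with 27 under carbodiimide/DMAP conditions to give 28.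

**Further compounds**

F1 | step 4 | methyl (4aS,7aR)-5,5-dichloro-4-methyl-6-oxo-1,4a,5,6,7,7a-hexahydro-2H-cyclopenta[c]pyridine-2-carboxylate | O=C1C(Cl)(Cl)[C@H]2[C@H](CN(C(=O)OC)C=C2C)C1
F2 | step 3 | rac-methyl (1R*,6S*,8S*)-7,7-dichloro-8-hydroxy-5-methyl-3-azabicyclo[4.2.0]oct-4-ene-3-carboxylate (racemate; one enantiomer drawn) | O[C@@H]1C(Cl)(Cl)[C@H]2[C@@H]1CN(C(=O)OC)C=C2C
F3 | step 3 | methyl (1S,6R,8R)-8-acetoxy-7,7-dichloro-5-methyl-3-azabicyclo[4.2.0]oct-4-ene-3-carboxylate | CC(=O)O[C@H]1C(Cl)(Cl)[C@@H]2[C@H]1CN(C(=O)OC)C=C2C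
F4 | step 3 | methyl (1R,6S,8S)-7,7-dichloro-8-hydroxy-5-methyl-3-azabicyclo[4.2.0]oct-4-ene-3-carboxylate | O[C@@H]1C(Cl)(Cl)[C@H]2[C@@H]1CN(C(=O)OC)C=C2C
F5 | step 17 | (4S,4aR,6S,7R,7aS)-2,4,7-trimethyloctahydro-1H-cyclopenta[c]pyridin-6-yl 4-nitrobenzoate | O=C(O[C@H]1C[C@H]2[C@H](CN(C)C[C@H]2C)[C@H]1C)c1ccc(cc1)[N+](=O)[O-]
F6 | step 17 | (4S,4aR,6S,7R,7aS)-2,4,7-trimethyloctahydro-1H-cyclopenta[c]pyridin-6-ol | O[C@H]1C[C@H]2[C@H](CN(C)C[C@H]2C)[C@H]1C
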